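The data were computed on assumed constants, noise included.

What is left of the starting material after 3.0 min is the question here, and the small part that went is easier to reckon than the large part that stayed.

| flask | starting material | second substrate | free enzyme | impurity | remark | time |
|---|---|---|---|---|---|---|
| oak | 2 mM | 2 mM | 0.40 µM | 0.30 µM | run made earlier |  |
| ash | 2 mM | 2 mM | 0.40 µM | 3.4 µM | run made earlier |  |
| Saturday's | 2.0 mM | 2.00 mM | 0.40 µM | 0.44 µM |  | 3.0 min |
| Wednesday's | 2.0 mM | 2.00 mM | 0.40 µM | 1.3 µM |  | 3.0 min |
| Tuesday's | 2.0 mM | 2.00 mM | 0.40 µM | 4.0 µM |  | 3.0 min |

| run | time / s | starting material / % | loaded enzyme / % | target / % | side product / % | second complex / % |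
|---|---|---|---|---|---|---|
| oak | 15.0 | 93.1 | 0 | 0.4 | 3.6 | 0 |
| oak | 40.0 | 87.8 | 0 | 1.2 | 8.8 | 0 |
| oak | 80.0 | 79.4 | 0.8 | 0.3 | 15.0 | 0 |
| oak | 120 | 73.3 | 0 | 1.1 | 20.3 | 0 |
| ash | 15.0 | 98.7 | 0 | 0.3 | 0.5 | 0.9 |
| ash | 40.0 | 99.6 | 0.7 | 0 | 1.3 | 0.3 |
| ash | 80.0 | 99.6 | 0 | 0.2 | 0.3 | 0 |
| ash | 120 | 100.0 | 0 | 0 | 0.1 | 0 |

(scatter of a reading: 0.5 percentage points)

- percent here means starting material units held: one side product counts as two
- the numbers in the tables scatter with a standard deviation of 0.5 percentage points
- a reading of starting material is of its free form alone

* which of these there is most of at the end, counted by the starting material in it, Saturday's (side product / loaded enzyme / target / second complex / starting material)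
* which of these there is most of at the end, counted by the starting material in it, Wednesday's (side product / loaded enzyme / target / second complex / starting material)
* which of these there is most of at the end, counted by the starting material in it, Tuesday's (side product / loaded enzyme / target / second complex / starting material)
* amount of the one of these that there is most of at the end, in percent of the starting material charged, Saturday's
* amount of the one of these that there is most of at the end, in percent of the starting material charged, Wednesday's
* amount of the one of these that there is most of at the end, in percent of the starting material charged, Tuesday's

Does a flask with more impurity than enzyme simply stand still? Not quite, since the enzyme takes time to die and consumes starting material while it lives, and the ash run, with its impurity in excess, shows a mean loss of 0.525%.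

How would you reckon that loss? I assume that loss goes with live enzyme, that death goes with live enzyme times impurity, and that one impurity takes one enzyme, so the loss per impurity used varies inversely with the impurity present and sums to a logarithm.

What does the oak run give? Its surplus enzyme loses 15 percentage points between 40.0 s and 120 s, and that line run back to the start leaves a burst of 4.95%, which, divided by the logarithm of charged enzyme over surplus enzyme, gives 3.57%: this is the ration, the starting material lost per unit of that logarithm, which for excess impurity is taken of charged impurity over impurity surviving.

Isn't that one line through scattered readings? It is, so I test it on ash, where the ration gives 0.447% against the mean loss of 0.525%, whose own scatter as a mean is 0.25 points.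

Is Saturday's finished in time, with the smallest surplus of impurity? The ration and the oak slope together give a death constant, and on that surplus the tail lasts about 49.3 s, short against 3.0 min.

Your figures, then? With enzyme as the limiting reagent of the killing, I reckon starting material at 91.4% for Saturday's, 98.7% for Wednesday's and 99.6% for Tuesday's.

The forecast also names starting material in each flask, but with 96%, 99.5% and 99.8%, on the ground that “the impurity binds enzyme tightly, roughly one to one”, so on Saturday's the two part.

The flasks give starting material as the most in Saturday's at 89.6%, starting material in Wednesday's at 98.3%, and starting material in Tuesday's at 99.5%.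

    starting material + free enzyme ⇌ first complex (K = 186 /M, k = 3.25 × 10⁶ /M/s)
    free enzyme + impurity → spent catalyst (k = 1.62 × 10⁶ /M/s)
    first complex → loaded enzyme + first product (k = 149 /s)
    starting material + first product ⇌ idle adduct, settled at all times (K = 1440 /M)
    second complex → free enzyme + target (k = 55.3 /s)
    starting material + target → side product (k = 129 /M/s)
    second substrate + loaded enzyme ⇌ second complex (K = 375 /M, k = 4.90 × 10⁵ /M/s)

In Saturday's the half-life of free enzyme against the impurity charged, 0.97 s, is short against the 3.0 min, and ten times as long leaves 89.5% of starting material, while the flask ended 1.8 points below the 91.4% reckoned from a ration of 3.57%. The flask like Wednesday's but with 3.2 × 10⁻⁴ mM of impurity, less than its enzyme, has surplus enzyme, so the ration plus the oak loss scaled to that surplus gives 68.2%, and it stands at 67.8%.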